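Your quick number hangs on 2.37 /M/d, the pool constant: the first-order decay rate of the pool, meaning all charged electrophile not yet product, divided by the mean [nucleophile] over the stretch. Replacing the falling [nucleophile] by its mean makes the stretch pseudo-first-order. That value is read from the last part of alpha.

| flask | electrophile | nucleophile | free base | protic impurity | remark | time |
|---|---|---|---|---|---|---|
| alpha | 0.28 M | 1.3 equiv | 2 equiv | 0.042 M | run made earlier |  |
| eta | 0.14 M | 1.3 equiv | 2 equiv | 0.028 M | run made earlier |  |
| grey | 0.28 M | 1.30 equiv | 2.00 equiv | 0.0280 M |  | 10 d |
| teal | 0.28 M | 1.30 equiv | 3.00 equiv | 0.0280 M |  | 10 d |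

| run | time / d | electrophile / % | product / % |
|---|---|---|---|
| alpha | 0.833 | 14.7 | 59.5 |
| alpha | 1.67 | 8.6 | 71.2 |
| alpha | 2.50 | 5.9 | 79.7 |
| alpha | 3.00 | 4.2 | 82.5 |
| alpha | 4.00 | 5.0 | 87.4 |
| alpha | 5.00 | 2.8 | 90.0 |
| alpha | 6.00 | 3.1 | 92.5 |
| eta | 0.833 | 20.0 | 42.6 |
| eta | 1.67 | 15.8 | 55.1 |
| eta | 2.50 | 12.2 | 63.2 |
| eta | 3.00 | 10.2 | 69.4 |
| eta | 4.00 | 8.3 | 72.6 |
| eta | 5.00 | 5.9 | 79.3 |
| eta | 6.00 | 6.5 | 82.3 |

(standard deviation of a reading: 1 percentage point)

- part of the electrophile that has reacted at the end, grey
- part of the electrophile that has reacted at the end, teal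
- what raising the equivalents of free base from its lowest to its highest value here does to the part of the electrophile that has reacted (changes below 5 percentage points count as none) (it falls / it rises / no change)

- what has gone from electrophile into another species counts as reacted, even if it can come back

Check the constant on eta, at 0.14 M: it reads 2.41 /M/d, level with alpha, though the concentration differs.

Now reckon grey. Start from alpha's last reading and assume the lower protic impurity, 0.0280 M against 0.042 M, changes nothing. Take mean [nucleophile] as 0.0945 M, midway between that reading and full conversion. The pool then falls to 3.06%. In alpha's later readings, free electrophile reads 31.7% of the pool, so my estimate is 0.970% free and 99.0% reacted.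

No run varies free base, so assume the constant holds for teal, which gets the same figure. Your hunch of no effect stands, since the whole pool is smaller than the 5 percentage points margin.

The forecast gave 98.8% for grey, 98.8% for teal and no change, with “free electrophile remains about 1–1.5%”, against my 99.0% for each.

The flask gives 99.2% for grey, 99.2% for teal and no change.

    electrophile + nucleophile → acid set free + product (k = 0.350 /M/h)
    nucleophile + acid set free ⇌ protonated nucleophile, settled at all times (K = 35.0 /M)
    acid set free + free base ⇌ salt of the base (K = 15000 /M, k = 15.0 /M/h)
    electrophile ⇌ dormant form (K = 1.60, k = 0.0770 /h)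
    protic impurity + free base → quenched reagent (k = 1.80 /M/h)

At 10.0 d, grey holds 0.809% electrophile and 1.65% dormant form, and teal holds 0.801% and 1.64%. Apply 2.37 /M/d to the neighbour of teal charged with 0.070 M electrophile, taking mean [nucleophile] between its charge and the 38% left at the end: the pool should fall to 22.5%. That neighbour ends with 80.1% product, a pool of 19.9%, and 92.8% of its electrophile reacted.

The readings were computed from invented constants, noise included.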